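**Retrosynthetic overview**

- Feature: in ring A the oxygens on C5, C7 and C8a alternate and C4a carries the C4 carbonyl. Ring A plus C4 is therefore an acylphloroglucinol, the fold of a 1,3,5,7-tetracarbonyl chain, and C6 and C8 remain as its two nucleophilic CH carbons.
- Key disconnections: C4a-C8a (Claisen) and O1-C2 (oxa-Michael), both made in one flask. The chain carries the C5, C7 and C8a carbonyls masked as a 4-hydroxy-2-pyranone and the C2 carbonyl masked as an alkyne carbon.
- Ring order: ring B is bought (1,2,4-trimethoxybenzene, oxygenated at C3' and iodinated at C1'), then ring A, then ring C. The chain is assembled by Sonogashira coupling, carbamoylation of the alkyne and acylation of the pyranone dianion.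
- End game: dibromination at C6 and C8, copper-mediated exchange of both bromides for methoxide, O-methylation at C5 and C7, hydrogenolysis of the 3'-benzyl ether.

Key step: step 9

Remark: atoms of open-chain intermediates carry the flavone numbers they will have in the product (C2 to C8a); the aryl halide is made as the iodide so that the alkyne coupling runs under mild conditions.

**Route**

Step 1
Reactants: 1 1,2,4-trimethoxybenzene
Product: 4 2,3,6-trimethoxyphenol, via aryllithium 2 (not isolated), via dimethyl arylboronate 3 (not isolated)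
Conditions: n-BuLi, THF, 0 °C to rt; B(OMe)3, −78 °C to rt; H2O2, AcOH, 0 °C to rt
Reagents that add atoms: hydrogen peroxide, OO
Why: Directed ortho-lithiation should take place at C3, the only position flanked by two methoxy groups, and borylation followed by oxidation of the boronate places the hydroxyl on that carbon.

Step 2
Reactants: 4 2,3,6-trimethoxyphenol
Product: 5 2,3,6-trimethoxyphenyl acetate
Conditions: Ac2O, pyridine, DMAP (cat.), CH2Cl2, rt
Reagents that add atoms: acetic anhydride, CC(=O)OC(C)=O
Why: DMAP-catalysed O-acylation turns the strongest donor of the ring into a weak one, so that the following substitution is steered by the methoxy groups.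

Step 3
Reactants: 5 2,3,6-trimethoxyphenyl acetate
Product: 6 3-iodo-2,5,6-trimethoxyphenyl acetate
Conditions: NIS, CF3CO2H (cat.), MeCN, rt
Reagents that add atoms: N-iodosuccinimide, O=C1CCC(=O)N1I
Why: Electrophilic aromatic iodination should go to the carbon that is para to one methoxy group and ortho to another (the future C1'), because the only other free carbon is para to the acetoxy group, a much weaker donor.

Step 4
Reactants: 6 3-iodo-2,5,6-trimethoxyphenyl acetate
Product: 8 3-(benzyloxy)-1-iodo-2,4,5-trimethoxybenzene, via iodophenol 7 (not isolated)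
Conditions: K2CO3, MeOH, rt; evaporation; BnBr, DMF, 50 °C
Reagents that add atoms: benzyl bromide, BrCc1ccccc1
Why: Carbonate-mediated methanolysis of the aryl acetate gives the potassium phenoxide, which is benzylated in the same flask (Williamson ether synthesis) to an ether that withstands organolithium and alkoxide reagents.

Step 5
Reactants: 8 3-(benzyloxy)-1-iodo-2,4,5-trimethoxybenzene; 9 trimethylsilylacetylene
Product: 10 {[3-(benzyloxy)-2,4,5-trimethoxyphenyl]ethynyl}trimethylsilane
Conditions: Pd(PPh3)2Cl2 (cat.), CuI (cat.), Et3N, THF, 50 °C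
Reagents that add atoms: none
Why: Sonogashira coupling of an aryl iodide should proceed under mild conditions even on this electron-rich ring, since oxidative addition of the C-I bond to zerovalent palladium is fast.

Step 6
Reactants: 10 {[3-(benzyloxy)-2,4,5-trimethoxyphenyl]ethynyl}trimethylsilane
Product: 11 3-(benzyloxy)-1-ethynyl-2,4,5-trimethoxybenzene
Conditions: K2CO3, MeOH–THF, rt
Reagents that add atoms: none
Why: Methoxide-induced protodesilylation cleaves the alkynyl C-Si bond selectively and leaves every ether untouched.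

Step 7
Reactants: 11 3-(benzyloxy)-1-ethynyl-2,4,5-trimethoxybenzene; 12 N-methoxy-N-methylcarbamoyl chloride
Product: 14 3-[3-(benzyloxy)-2,4,5-trimethoxyphenyl]-N-methoxy-N-methylprop-2-ynamide, via lithium acetylide 13 (not isolated)
Conditions: n-BuLi, THF, −78 °C; ClC(O)N(OMe)Me, −78 to 0 °C
Reagents that add atoms: none
Why: Nucleophilic acyl substitution of the carbamoyl chloride by the lithium acetylide installs C4 directly as the alkynyl Weinreb amide, chloride being the only good leaving group.

Step 8
Reactants: 15 4-hydroxy-6-methyl-2H-pyran-2-one; 14 3-[3-(benzyloxy)-2,4,5-trimethoxyphenyl]-N-methoxy-N-methylprop-2-ynamide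
Product: 17 6-{4-[3-(benzyloxy)-2,4,5-trimethoxyphenyl]-2-oxobut-3-yn-1-yl}-4-hydroxy-2H-pyran-2-one, via pyranone dianion 16 (not isolated)
Conditions: 15 (2 equiv), LiN(i-Pr)2 (4.2 equiv), THF, −78 to −20 °C; 14, −78 °C; inverse quench into cold 1 M HCl
Reagents that add atoms: none
Why: The O,C-dianion reacts at its methyl-derived carbon as a vinylogous enolate with the Weinreb amide (Weinreb ketone synthesis), and the chelated tetrahedral adduct should persist until the cold acid quench, so that no free ynone is exposed to carbanion or amine.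

Step 9
Reactants: 17 6-{4-[3-(benzyloxy)-2,4,5-trimethoxyphenyl]-2-oxobut-3-yn-1-yl}-4-hydroxy-2H-pyran-2-one
Product: 20 2-[3-(benzyloxy)-2,4,5-trimethoxyphenyl]-5,7-dihydroxy-4H-chromen-4-one, via triketo ester 18 (not isolated), via trihydroxyphenyl ynone 19 (not isolated)
Conditions: Mg(OMe)2 (5 equiv), MeOH, reflux; then 2 M HCl, rt
Reagents that add atoms: none
Why: Proposed new method: Mg(OMe)2 should methanolyse the lactone of 17 (a known opening of 4-hydroxy-2-pyranones) to the magnesium chelate of triketo ester 18, whose C4a carbanion, doubly activated by the C4 and C5 carbonyls, attacks the ester carbon in a 6-exo-trig Claisen condensation that forms C4a-C8a, expels methoxide and after enolisation gives ring A of 19. One of the two equivalent ortho phenoxides of 19 then adds to the ynone β-carbon in a 6-endo-dig oxa-Michael closure (O1-C2) that forms ring C, and no stereocentre arises. The closest known reactions are the alkoxide-induced rearrangement of 6-acylmethyl-4-hydroxy-2-pyranones and 3,5,7-triketo esters to acylphloroglucinols and the base-induced cyclisation of 2-hydroxyaryl ynones to flavones, which have not been combined in one operation on a chain that ends in an ynone. The step needs Claisen folding to win over aldol attack of C8 on the C4 carbonyl and over carbon-Michael attack of C6 on C2; the ketone carbonyls are expected to be enolised first as magnesium enolates and so to be poor aldol acceptors, while the ester stays electrophilic and no hydroxide is present to turn it into an inert carboxylate. It also needs 6-endo rather than 5-exo (aurone) closure, which the β-polarisation of the ynone favours and which becomes the only path once methanol has added to the triple bond, because that adduct has the same oxidation level and can close only at C2 by addition-elimination. Early attack of the C5 enolate oxygen on C2 would give a 2-aryl-4-pyranone that can still undergo the same Claisen closure and, ring A being symmetric, converges on 20, and the acid work-up should complete any unfinished closure of ring C.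

Step 10
Reactants: 20 2-[3-(benzyloxy)-2,4,5-trimethoxyphenyl]-5,7-dihydroxy-4H-chromen-4-one
Product: 21 2-[3-(benzyloxy)-2,4,5-trimethoxyphenyl]-6,8-dibromo-5,7-dihydroxy-4H-chromen-4-one
Conditions: NBS (2.05 equiv), THF, −10 °C to rt
Reagents that add atoms: N-bromosuccinimide, O=C1CCC(=O)N1Br
Why: Electrophilic aromatic bromination should take C6 and C8, each ortho or para to both free hydroxyls of the phloroglucinol ring, well before the single free carbon of ring B or C3.

Step 11
Reactants: 21 2-[3-(benzyloxy)-2,4,5-trimethoxyphenyl]-6,8-dibromo-5,7-dihydroxy-4H-chromen-4-one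
Product: 22 2-[3-(benzyloxy)-2,4,5-trimethoxyphenyl]-5,7-dihydroxy-6,8-dimethoxy-4H-chromen-4-one
Conditions: NaOMe (excess), CuBr (0.3 equiv), DMF–MeOH, 110 °C, N2; then dilute HCl
Reagents that add atoms: sodium methoxide, [Na+].[O-]C
Why: Copper-mediated substitution of aryl bromide by methoxide (Ullmann-type ether synthesis) is established for bromophenols and for 6,8-dibromo-5,7-dihydroxyflavones, and the bis-phenoxide shields the pyranone ring from attack by methoxide.

Step 12
Reactants: 22 2-[3-(benzyloxy)-2,4,5-trimethoxyphenyl]-5,7-dihydroxy-6,8-dimethoxy-4H-chromen-4-one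
Product: 23 2-[3-(benzyloxy)-2,4,5-trimethoxyphenyl]-5,6,7,8-tetramethoxy-4H-chromen-4-one
Conditions: Me2SO4 (excess), K2CO3, acetone, reflux
Reagents that add atoms: dimethyl sulfate, COS(=O)(=O)OC
Why: Williamson methylation with excess reagent at reflux should alkylate both the C7 hydroxyl and the hydrogen-bonded C5 hydroxyl, the only free hydroxyls in the molecule.

Step 13
Reactants: 23 2-[3-(benzyloxy)-2,4,5-trimethoxyphenyl]-5,6,7,8-tetramethoxy-4H-chromen-4-one
Product: 24 Agehoustin C
Conditions: H2 (1 atm), 10% Pd/C, EtOAc–MeOH, rt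
Reagents that add atoms: none
Why: Catalytic hydrogenolysis cleaves the benzylic C-O bond to free the 3'-hydroxyl, while the C2-C3 bond of the flavone is not expected to be reduced at one atmosphere.

**Compound list**

1 | 1,2,4-trimethoxybenzene | COc1ccc(OC)c(OC)c1 | starting material
2 | (2,3,6-trimethoxyphenyl)lithium | [Li]c1c(OC)ccc(OC)c1OC | intermediate (not isolated)
3 | dimethyl (2,3,6-trimethoxyphenyl)boronate | COB(OC)c1c(OC)ccc(OC)c1OC | intermediate (not isolated)
4 | 2,3,6-trimethoxyphenol | Oc1c(OC)ccc(OC)c1OC | intermediate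
5 | 2,3,6-trimethoxyphenyl acetate | CC(=O)Oc1c(OC)ccc(OC)c1OC | intermediate
6 | 3-iodo-2,5,6-trimethoxyphenyl acetate | CC(=O)Oc1c(OC)c(I)cc(OC)c1OC | intermediate
7 | 3-iodo-2,5,6-trimethoxyphenol (formed as its potassium salt) | Oc1c(OC)c(I)cc(OC)c1OC | intermediate (not isolated)
8 | 3-(benzyloxy)-1-iodo-2,4,5-trimethoxybenzene | COc1cc(I)c(OC)c(OCc2ccccc2)c1OC | intermediate
9 | trimethylsilylacetylene | C#C[Si](C)(C)C | starting material
10 | {[3-(benzyloxy)-2,4,5-trimethoxyphenyl]ethynyl}trimethylsilane | COc1cc(C#C[Si](C)(C)C)c(OC)c(OCc2ccccc2)c1OC | intermediate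
11 | 3-(benzyloxy)-1-ethynyl-2,4,5-trimethoxybenzene | COc1cc(C#C)c(OC)c(OCc2ccccc2)c1OC | intermediate
12 | N-methoxy-N-methylcarbamoyl chloride | CON(C)C(Cl)=O | starting material
13 | {[3-(benzyloxy)-2,4,5-trimethoxyphenyl]ethynyl}lithium | COc1cc(C#C[Li])c(OC)c(OCc2ccccc2)c1OC | intermediate (not isolated)
14 | 3-[3-(benzyloxy)-2,4,5-trimethoxyphenyl]-N-methoxy-N-methylprop-2-ynamide | COc1cc(C#CC(=O)N(C)OC)c(OC)c(OCc2ccccc2)c1OC | intermediate
15 | 4-hydroxy-6-methyl-2H-pyran-2-one | Cc1cc(O)cc(=O)o1 | starting material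
16 | dilithium O,C-dianion of 4-hydroxy-6-methyl-2H-pyran-2-one (lithium on O4 and on the methyl carbon) | [Li]Cc1cc(O[Li])cc(=O)o1 | intermediate (not isolated)
17 | 6-{4-[3-(benzyloxy)-2,4,5-trimethoxyphenyl]-2-oxobut-3-yn-1-yl}-4-hydroxy-2H-pyran-2-one | O=C(Cc1cc(O)cc(=O)o1)C#Cc1cc(OC)c(OC)c(OCc2ccccc2)c1OC | intermediate
18 | methyl 9-[3-(benzyloxy)-2,4,5-trimethoxyphenyl]-3,5,7-trioxonon-8-ynoate (formed as its magnesium chelate) | COC(=O)CC(=O)CC(=O)CC(=O)C#Cc1cc(OC)c(OC)c(OCc2ccccc2)c1OC | intermediate (not isolated)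
19 | 3-[3-(benzyloxy)-2,4,5-trimethoxyphenyl]-1-(2,4,6-trihydroxyphenyl)prop-2-yn-1-one | O=C(C#Cc1cc(OC)c(OC)c(OCc2ccccc2)c1OC)c1c(O)cc(O)cc1O | intermediate (not isolated)
20 | 2-[3-(benzyloxy)-2,4,5-trimethoxyphenyl]-5,7-dihydroxy-4H-chromen-4-one (3'-benzyloxy-5,7-dihydroxy-2',4',5'-trimethoxyflavone) | COc1cc(-c2cc(=O)c3c(O)cc(O)cc3o2)c(OC)c(OCc2ccccc2)c1OC | intermediate
21 | 2-[3-(benzyloxy)-2,4,5-trimethoxyphenyl]-6,8-dibromo-5,7-dihydroxy-4H-chromen-4-one | COc1cc(-c2cc(=O)c3c(O)c(Br)c(O)c(Br)c3o2)c(OC)c(OCc2ccccc2)c1OC | intermediate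
22 | 2-[3-(benzyloxy)-2,4,5-trimethoxyphenyl]-5,7-dihydroxy-6,8-dimethoxy-4H-chromen-4-one | COc1cc(-c2cc(=O)c3c(O)c(OC)c(O)c(OC)c3o2)c(OC)c(OCc2ccccc2)c1OC | intermediate
23 | 2-[3-(benzyloxy)-2,4,5-trimethoxyphenyl]-5,6,7,8-tetramethoxy-4H-chromen-4-one | COc1cc(-c2cc(=O)c3c(OC)c(OC)c(OC)c(OC)c3o2)c(OC)c(OCc2ccccc2)c1OC | intermediate
24 | Agehoustin C, 2-(3-hydroxy-2,4,5-trimethoxyphenyl)-5,6,7,8-tetramethoxy-4H-chromen-4-one (no stereocentre) | COc1cc(-c2cc(=O)c3c(OC)c(OC)c(OC)c(OC)c3o2)c(OC)c(O)c1OC | target

**Step count and risks**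

Total step count: 13. Longest linear sequence: 13 steps (1 to 24).

Steps most likely to fail:

1. Step 9 (key step). What may go wrong: the opened chain folds by aldol attack of C8 on the C4 carbonyl or by carbon-Michael attack of C6 on C2 in place of the Claisen closure, or phenoxide closes 5-exo to an aurone. Fallback with known chemistry, setting out from alkyne 11 and returning at flavone 20: 11 is lithiated (n-BuLi, THF, −78 °C) and added to 2,4,6-tris(methoxymethoxy)benzaldehyde F1, itself made from 2,4,6-trihydroxybenzaldehyde with NaH and MOMCl in DMF. This should give racemic 3-[3-(benzyloxy)-2,4,5-trimethoxyphenyl]-1-[2,4,6-tris(methoxymethoxy)phenyl]prop-2-yn-1-ol F2, which MnO2 in CH2Cl2 should oxidise to 3-[3-(benzyloxy)-2,4,5-trimethoxyphenyl]-1-[2,4,6-tris(methoxymethoxy)phenyl]prop-2-yn-1-one F3. HCl in MeOH at 40 °C removes the three acetals to give 19, and K2CO3 in acetone closes it to 20 by the established 6-endo-dig cyclisation of 2-hydroxyaryl ynones. Ring A is then bought and not built.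

2. Step 8. What may go wrong: conjugate addition of the soft dianion to the ynamide, or of the released N,O-dimethylhydroxylamine to the new ynone during the quench. Fallback, setting out from alkyne 11 and pyranone 15 and returning at 17: acetylide 13 is formylated with DMF to 3-[3-(benzyloxy)-2,4,5-trimethoxyphenyl]prop-2-ynal F4. Dianion 16 adds 1,2 to this aldehyde (aldol-type addition) to give racemic 6-{4-[3-(benzyloxy)-2,4,5-trimethoxyphenyl]-2-hydroxybut-3-yn-1-yl}-4-hydroxy-2H-pyran-2-one F5, and activated MnO2 in CH2Cl2–acetone oxidises the propargylic alcohol to 17.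

3. Step 11. What may go wrong: reductive loss of bromine in competition with substitution at two hindered positions, air oxidation of the electron-rich bis-phenoxide, or opening of ring C by methoxide. Fallback, setting out from dibromide 21 and returning at 23, in which the C6 and C8 oxygens come from boron oxidation: 21 is methylated (Me2SO4, K2CO3, acetone, reflux) to 2-[3-(benzyloxy)-2,4,5-trimethoxyphenyl]-6,8-dibromo-5,7-dimethoxy-4H-chromen-4-one F6. Miyaura borylation (B2pin2, Pd(OAc)2, SPhos, KOAc, dioxane, 90 °C) should give 2-[3-(benzyloxy)-2,4,5-trimethoxyphenyl]-5,7-dimethoxy-6,8-bis(4,4,5,5-tetramethyl-1,3,2-dioxaborolan-2-yl)-4H-chromen-4-one F7. Oxidation (H2O2, NaHCO3, THF–water, 0 °C) gives 2-[3-(benzyloxy)-2,4,5-trimethoxyphenyl]-6,8-dihydroxy-5,7-dimethoxy-4H-chromen-4-one F8, and MeI with K2CO3 in DMF methylates both hydroxyls to give 23.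

**Further compounds**

F1 | step 9 | 2,4,6-tris(methoxymethoxy)benzaldehyde | COCOc1cc(OCOC)c(C=O)c(OCOC)c1
F2 | step 9 | 3-[3-(benzyloxy)-2,4,5-trimethoxyphenyl]-1-[2,4,6-tris(methoxymethoxy)phenyl]prop-2-yn-1-ol (racemic) | COCOc1cc(OCOC)c(C(O)C#Cc2cc(OC)c(OC)c(OCc3ccccc3)c2OC)c(OCOC)c1
F3 | step 9 | 3-[3-(benzyloxy)-2,4,5-trimethoxyphenyl]-1-[2,4,6-tris(methoxymethoxy)phenyl]prop-2-yn-1-one | COCOc1cc(OCOC)c(C(=O)C#Cc2cc(OC)c(OC)c(OCc3ccccc3)c2OC)c(OCOC)c1
F4 | step 8 | 3-[3-(benzyloxy)-2,4,5-trimethoxyphenyl]prop-2-ynal | COc1cc(C#CC=O)c(OC)c(OCc2ccccc2)c1OC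
F5 | step 8 | 6-{4-[3-(benzyloxy)-2,4,5-trimethoxyphenyl]-2-hydroxybut-3-yn-1-yl}-4-hydroxy-2H-pyran-2-one (racemic) | OC(Cc1cc(O)cc(=O)o1)C#Cc1cc(OC)c(OC)c(OCc2ccccc2)c1OC
F6 | step 11 | 2-[3-(benzyloxy)-2,4,5-trimethoxyphenyl]-6,8-dibromo-5,7-dimethoxy-4H-chromen-4-one | COc1cc(-c2cc(=O)c3c(OC)c(Br)c(OC)c(Br)c3o2)c(OC)c(OCc2ccccc2)c1OC
F7 | step 11 | 2-[3-(benzyloxy)-2,4,5-trimethoxyphenyl]-5,7-dimethoxy-6,8-bis(4,4,5,5-tetramethyl-1,3,2-dioxaborolan-2-yl)-4H-chromen-4-one | COc1cc(-c2cc(=O)c3c(OC)c(B4OC(C)(C)C(C)(C)O4)c(OC)c(B5OC(C)(C)C(C)(C)O5)c3o2)c(OC)c(OCc2ccccc2)c1OC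
F8 | step 11 | 2-[3-(benzyloxy)-2,4,5-trimethoxyphenyl]-6,8-dihydroxy-5,7-dimethoxy-4H-chromen-4-one | COc1cc(-c2cc(=O)c3c(OC)c(O)c(OC)c(O)c3o2)c(OC)c(OCc2ccccc2)c1OC
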